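**Retrosynthetic overview**

1. The route rests on ring B, a resorcinol whose C2 oxygen must end as OCH3 and whose C4 oxygen must carry the ring A acyl group, with the ester carbon to ring C on C1 and CH3 on C6. The target has no stereocentre.
2. Last disconnections: five benzyl groups (hydrogenolysis) and the ester between the ring A carbonyl and O–C4 of ring B. Ring A comes from orsellinic acid by hydroxylation at C5.
3. Key disconnection: ring B is opened into a diazoketone that already carries the ring C aryl ester, and a silyloxyacetylene. The benzannulation forms C5–C6, C2–C3, C4–C5 and C1–C2 and leaves the C2 hydroxyl free and the C4 oxygen silylated.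
4. The diazoketone comes from butane-2,3-dione by Wittig olefination and deacylative diazo transfer (diazomethane would add to the electron-poor alkene). The ring C phenol comes from orsellinic acid.
5. Ring order: rings C and A are taken preformed; ring B is the only ring that is built.

Key step: step 12

Remark: salts formed by simple proton transfer (phenoxides, carboxylates, enolates, the lithium acetylide of 16) count as ionised forms of the numbered compounds and carry no number of their own; chloroacetaldehyde 13 is used as the anhydrous monomer.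

**Route**

Step 1
Reactants: 1 orsellinic acid (2,4-dihydroxy-6-methylbenzoic acid)
Product: 2 benzyl 2,4-dihydroxy-6-methylbenzoate
Conditions: BnBr (1.05 equiv), KHCO3, DMF, 20 °C
Reagents that add atoms: benzyl bromide, BrCc1ccccc1
Why: KHCO3 ionises only the carboxylic acid, and SN2 alkylation of the carboxylate by benzyl bromide should give the ester without touching the phenols (carboxylate O-alkylation).

Step 2
Reactants: 2 benzyl 2,4-dihydroxy-6-methylbenzoate
Product: 3 benzyl 2-hydroxy-4-(methoxymethoxy)-6-methylbenzoate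
Conditions: MOMCl (1.1 equiv), i-Pr2NEt, CH2Cl2, 0 °C
Reagents that add atoms: chloromethyl methyl ether, COCCl
Why: The 4-hydroxyl is the only phenol not hydrogen-bonded to the ester carbonyl, so Williamson-type alkylation with MOMCl and a hindered amine should protect it alone.

Step 3
Reactants: 3 benzyl 2-hydroxy-4-(methoxymethoxy)-6-methylbenzoate
Product: 4 benzyl 2-(benzyloxy)-4-(methoxymethoxy)-6-methylbenzoate
Conditions: BnBr (1.5 equiv), K2CO3, DMF, 60 °C
Reagents that add atoms: benzyl bromide, BrCc1ccccc1
Why: Williamson etherification of the chelated 2-hydroxyl under K2CO3/DMF, to which the acetal and the hindered ester are inert.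

Step 4
Reactants: 4 benzyl 2-(benzyloxy)-4-(methoxymethoxy)-6-methylbenzoate
Product: 5 benzyl 2-(benzyloxy)-4-hydroxy-6-methylbenzoate (ring C phenol)
Conditions: HCl (cat.), MeOH/THF, 45 °C
Reagents that add atoms: none
Why: Acid-catalysed acetal exchange with methanol removes the MOM group as dimethoxymethane, while the benzyl ether and the doubly ortho-substituted benzyl ester are not attacked.

Step 5
Reactants: 6 butane-2,3-dione; 7 methyl (triphenylphosphoranylidene)acetate
Product: 8 methyl (E)-3-methyl-4-oxopent-2-enoate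
Conditions: 6 (2 equiv), CH2Cl2, 0 → 20 °C
Reagents that add atoms: none
Why: Wittig olefination of one carbonyl of the symmetrical diketone by the stabilised ylide should give the E enoate (acetyl trans to ester) under the usual thermodynamic control, with excess diketone suppressing double olefination.

Step 6
Reactants: 8 methyl (E)-3-methyl-4-oxopent-2-enoate
Product: 9 methyl (E)-7,7,7-trifluoro-3-methyl-4,6-dioxohept-2-enoate
Conditions: LiN(SiMe3)2 (1.1 equiv), THF, −78 °C (8 added to the base); CF3CO2CH2CF3 (1.2 equiv), −78 °C; then aq HCl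
Reagents that add atoms: 2,2,2-trifluoroethyl trifluoroacetate, O=C(OCC(F)(F)F)C(F)(F)F
Why: Kinetic deprotonation at the acetyl methyl group, the only α-position of the ketone, and Claisen-type C-acylation by the trifluoroacetate should give the 1,3-diketone that activates this carbon for diazo transfer.

Step 7
Reactants: 9 methyl (E)-7,7,7-trifluoro-3-methyl-4,6-dioxohept-2-enoate
Product: 10 methyl (E)-5-diazo-3-methyl-4-oxopent-2-enoate
Conditions: MsN3 (1.5 equiv), Et3N (1.5 equiv), H2O (1 equiv), MeCN, 20 °C
Reagents that add atoms: methanesulfonyl azide, CS(=O)(=O)N=[N+]=[N-]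
Why: Deacylative (Regitz-type) diazo transfer: the sulfonyl azide adds to the diketone enolate and the adduct loses the trifluoroacetyl group as the N-acylsulfonamide, which should give the diazoketone without diazomethane, a dipole that would add to the electron-poor alkene.

Step 8
Reactants: 10 methyl (E)-5-diazo-3-methyl-4-oxopent-2-enoate
Product: 11 (E)-5-diazo-3-methyl-4-oxopent-2-enoic acid
Conditions: LiOH (1.1 equiv), THF/H2O, 0 °C; then 10% aq citric acid, 0 °C
Reagents that add atoms: lithium hydroxide, [Li+].[OH-]
Why: Saponification of the unhindered methyl ester by hydroxide at 0 °C, a medium in which diazoketones are stable, followed by mild acidification with citric acid so that the diazo carbon is not protonated.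

Step 9
Reactants: 11 (E)-5-diazo-3-methyl-4-oxopent-2-enoic acid; 5 benzyl 2-(benzyloxy)-4-hydroxy-6-methylbenzoate
Product: 12 benzyl 2-(benzyloxy)-4-{[(2E)-5-diazo-3-methyl-4-oxopent-2-enoyl]oxy}-6-methylbenzoate (diazoketone)
Conditions: DCC (1.1 equiv), DMAP (0.1 equiv), CH2Cl2, 0 → 20 °C
Reagents that add atoms: none
Why: Steglich esterification: the carbodiimide activates the unhindered enoic acid and DMAP transfers the acyl group to the only free phenol of 5 under neutral conditions that leave the diazoketone and the E alkene untouched, so the aryl ester is made before ring B exists and is not yet hindered.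

Step 10
Reactants: 13 chloroacetaldehyde; 14 triisopropylsilyl trifluoromethanesulfonate
Product: 15 (2-chloroethenyl)oxy-triisopropylsilane (2-chlorovinyl triisopropylsilyl ether, E/Z mixture)
Conditions: i-Pr2NEt (1.3 equiv), CH2Cl2, −78 → 0 °C
Reagents that add atoms: none
Why: Soft enolisation: the silyl triflate activates the aldehyde oxygen and the hindered amine removes the acidic proton next to chlorine, which should give the silyl enol ether by O-silylation (both alkene isomers are usable).

Step 11
Reactants: 15 (2-chloroethenyl)oxy-triisopropylsilane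
Product: 16 (triisopropylsilyloxy)acetylene
Conditions: LiN(i-Pr)2 (2.2 equiv), THF, −78 °C; then H2O
Reagents that add atoms: none
Why: Base-induced dehydrochlorination of a 2-halovinyl ether, the classical route to alkynyl ethers, should give the ynol ether as its lithium acetylide, which water protonates; the bulky silyl group is expected to resist attack at silicon.

Step 12
Reactants: 12 diazoketone; 16 (triisopropylsilyloxy)acetylene
Product: 21 benzyl 2-(benzyloxy)-4-{[2-hydroxy-6-methyl-4-(triisopropylsilyloxy)benzoyl]oxy}-6-methylbenzoate, via vinylketene 17 (not isolated), via vinylcyclobutenone 18 (not isolated), via dienylketene 19 (not isolated), via cyclohexadienone 20 (not isolated)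
Conditions: 16 (3 equiv), ClCH2CH2Cl, hν (365 nm), 20 °C; then 80 °C
Reagents that add atoms: none
Why: Light expels N2 from 12 and the Wolff 1,2-shift of the alkenyl group gives vinylketene 17 (C5–C6), whose ketene C=C adds to the ynol ether 16 in a [2+2] cycloaddition to the 3-silyloxy-4-alkenylcyclobutenone 18 (C2–C3 and C4–C5). Four-electron electrocyclic opening of 18 (reversible, completed at 80 °C) gives dienylketene 19, and ring B closes by six-electron electrocyclization of the ketene carbon onto the ester-bearing alkene carbon (C1–C2) to dienone 20, which enolises to the phenol. The closest known reaction type is the Danheiser benzannulation in its diazoketone form with silyloxyalkynes, which delivers resorcinol monosilyl ethers. No stereocentre is created that survives: the sp3 carbons of 18 and 20 are racemic and disappear on ring opening and on aromatisation. The step needs regioselectivity in the [2+2] event, and this is secured by the polarisation of 16, whose unsubstituted carbon is the nucleophilic terminus and bonds to the electrophilic ketene carbonyl carbon, so that the silylated oxygen ends at C4 (meta to the new C2 hydroxyl, para to C1). It also needs the ester on the outside of the triene terminus, which the E alkene of 12 provides; 365 nm light is chosen to spare the aryl ester and to limit E/Z scrambling.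

Step 13
Reactants: 21 benzyl 2-(benzyloxy)-4-{[2-hydroxy-6-methyl-4-(triisopropylsilyloxy)benzoyl]oxy}-6-methylbenzoate
Product: 22 benzyl 2-(benzyloxy)-4-{[2-methoxy-6-methyl-4-(triisopropylsilyloxy)benzoyl]oxy}-6-methylbenzoate
Conditions: MeOH (3 equiv), PPh3, DIAD, THF, 0 → 20 °C
Reagents that add atoms: methanol, CO
Why: Mitsunobu etherification: the chelated phenol is acidic enough to protonate the betaine and its phenoxide takes the methyl group from the methoxyphosphonium ion by SN2, under neutral conditions that spare the silyl ether and both aryl esters.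

Step 14
Reactants: 22 benzyl 2-(benzyloxy)-4-{[2-methoxy-6-methyl-4-(triisopropylsilyloxy)benzoyl]oxy}-6-methylbenzoate
Product: 23 benzyl 2-(benzyloxy)-4-[(4-hydroxy-2-methoxy-6-methylbenzoyl)oxy]-6-methylbenzoate
Conditions: Bu4NF (1.1 equiv), AcOH (1.2 equiv), THF, 0 °C
Reagents that add atoms: none
Why: Fluoride cleaves the aryl O–Si bond (desilylation driven by the strong Si–F bond), and acetic acid protonates the phenoxide at once so that it cannot transesterify the depside ester.

Step 15
Reactants: 2 benzyl 2,4-dihydroxy-6-methylbenzoate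
Product: 25 benzyl 2,4,5-trihydroxy-6-methylbenzoate, via aryl sulfate 24 (not isolated)
Conditions: K2S2O8 (1.1 equiv), aq KOH, 0 → 20 °C, N2; then aq HCl, 80 °C
Reagents that add atoms: potassium peroxodisulfate, [K+].[K+].[O-]S(=O)(=O)OOS(=O)(=O)[O-]
Why: Elbs persulfate oxidation: the phenoxide attacks the peroxide oxygen through the carbon para to the C2 oxygen, and C5 is the only free position para to a phenoxide (para to the C4 oxygen is the blocked C1), so that acid hydrolysis of the aryl sulfate should give the 5-hydroxy compound.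

Step 16
Reactants: 25 benzyl 2,4,5-trihydroxy-6-methylbenzoate
Product: 26 benzyl 2,4,5-tris(benzyloxy)-6-methylbenzoate
Conditions: BnBr (3.5 equiv), K2CO3, DMF, 60 °C, N2
Reagents that add atoms: benzyl bromide, BrCc1ccccc1
Why: Williamson benzylation of all three phenols with K2CO3 in DMF under exclusion of air, because the hydroxyquinol is oxidised easily in base.

Step 17
Reactants: 26 benzyl 2,4,5-tris(benzyloxy)-6-methylbenzoate
Product: 27 2,4,5-tris(benzyloxy)-6-methylbenzoic acid
Conditions: KOH, DMSO/H2O, 90 °C; then aq HCl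
Reagents that add atoms: potassium hydroxide, [K+].[OH-]
Why: Saponification of the doubly ortho-substituted benzoate needs hydroxide in aqueous DMSO at 90 °C, conditions that the benzyl ethers withstand.

Step 18
Reactants: 27 2,4,5-tris(benzyloxy)-6-methylbenzoic acid; 23 benzyl 2-(benzyloxy)-4-[(4-hydroxy-2-methoxy-6-methylbenzoyl)oxy]-6-methylbenzoate
Product: 29 benzyl 2-(benzyloxy)-4-[(2-methoxy-6-methyl-4-{[2,4,5-tris(benzyloxy)-6-methylbenzoyl]oxy}benzoyl)oxy]-6-methylbenzoate, via acid chloride 28 (not isolated)
Conditions: (COCl)2, DMF (cat.), CH2Cl2, 0 → 20 °C, evaporate; then 23, Et3N, DMAP (cat.), CH2Cl2, 0 → 20 °C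
Reagents that add atoms: none
Why: Acid chloride formation under DMF catalysis and DMAP-catalysed acylation (nucleophilic catalysis) of the single free phenol of 23 should overcome the hindrance of the 2,6-disubstituted acyl group.

Step 19
Reactants: 29 protected tridepside
Product: 30 target
Conditions: H2 (1 atm), Pd/C, EtOAc, 20 °C
Reagents that add atoms: none
Why: Hydrogenolysis of the five benzylic C–O bonds (three ethers on ring A, the ether and the ester on ring C) over palladium on carbon, which leaves the aryl esters and the methyl ether intact.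

**Compound list**

1 | orsellinic acid (2,4-dihydroxy-6-methylbenzoic acid) | Cc1cc(O)cc(O)c1C(=O)O | starting material
2 | benzyl 2,4-dihydroxy-6-methylbenzoate | Cc1cc(O)cc(O)c1C(=O)OCc1ccccc1 | intermediate
3 | benzyl 2-hydroxy-4-(methoxymethoxy)-6-methylbenzoate | COCOc1cc(C)c(C(=O)OCc2ccccc2)c(O)c1 | intermediate
4 | benzyl 2-(benzyloxy)-4-(methoxymethoxy)-6-methylbenzoate | COCOc1cc(C)c(C(=O)OCc2ccccc2)c(OCc2ccccc2)c1 | intermediate
5 | benzyl 2-(benzyloxy)-4-hydroxy-6-methylbenzoate | Oc1cc(C)c(C(=O)OCc2ccccc2)c(OCc2ccccc2)c1 | intermediate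
6 | butane-2,3-dione | CC(=O)C(C)=O | starting material
7 | methyl (triphenylphosphoranylidene)acetate | COC(=O)C=P(c1ccccc1)(c1ccccc1)c1ccccc1 | starting material
8 | methyl (E)-3-methyl-4-oxopent-2-enoate | COC(=O)/C=C(\C)C(C)=O | intermediate
9 | methyl (E)-7,7,7-trifluoro-3-methyl-4,6-dioxohept-2-enoate | COC(=O)/C=C(\C)C(=O)CC(=O)C(F)(F)F | intermediate
10 | methyl (E)-5-diazo-3-methyl-4-oxopent-2-enoate | COC(=O)/C=C(\C)C(=O)C=[N+]=[N-] | intermediate
11 | (E)-5-diazo-3-methyl-4-oxopent-2-enoic acid | OC(=O)/C=C(\C)C(=O)C=[N+]=[N-] | intermediate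
12 | benzyl 2-(benzyloxy)-4-{[(2E)-5-diazo-3-methyl-4-oxopent-2-enoyl]oxy}-6-methylbenzoate | [N-]=[N+]=CC(=O)/C(C)=C/C(=O)Oc1cc(C)c(C(=O)OCc2ccccc2)c(OCc2ccccc2)c1 | intermediate
13 | chloroacetaldehyde | O=CCCl | starting material
14 | triisopropylsilyl trifluoromethanesulfonate | CC(C)[Si](OS(=O)(=O)C(F)(F)F)(C(C)C)C(C)C | starting material
15 | (2-chloroethenyl)oxy-triisopropylsilane, E/Z mixture | ClC=CO[Si](C(C)C)(C(C)C)C(C)C | intermediate
16 | (triisopropylsilyloxy)acetylene | C#CO[Si](C(C)C)(C(C)C)C(C)C | intermediate
17 | vinylketene: benzyl 2-(benzyloxy)-6-methyl-4-{[(2E)-3-methyl-5-oxopenta-2,4-dienoyl]oxy}benzoate | O=C=C/C(C)=C/C(=O)Oc1cc(C)c(C(=O)OCc2ccccc2)c(OCc2ccccc2)c1 | intermediate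
18 | vinylcyclobutenone: the ring C aryl ester of (2E)-3-[4-oxo-2-(triisopropylsilyloxy)cyclobut-2-en-1-yl]but-2-enoic acid, racemic | O=C1C=C(O[Si](C(C)C)(C(C)C)C(C)C)C1/C(C)=C/C(=O)Oc1cc(C)c(C(=O)OCc2ccccc2)c(OCc2ccccc2)c1 | intermediate
19 | dienylketene: the ring C aryl ester of (2E,4E)-3-methyl-7-oxo-5-(triisopropylsilyloxy)hepta-2,4,6-trienoic acid (C3 and C6 cis across C4=C5) | O=C=C/C(O[Si](C(C)C)(C(C)C)C(C)C)=C\C(C)=C\C(=O)Oc1cc(C)c(C(=O)OCc2ccccc2)c(OCc2ccccc2)c1 | intermediate
20 | cyclohexadienone: the ring C aryl ester of 2-methyl-6-oxo-4-(triisopropylsilyloxy)cyclohexa-2,4-diene-1-carboxylic acid, racemic | O=C1C=C(O[Si](C(C)C)(C(C)C)C(C)C)C=C(C)C1C(=O)Oc1cc(C)c(C(=O)OCc2ccccc2)c(OCc2ccccc2)c1 | intermediate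
21 | benzyl 2-(benzyloxy)-4-{[2-hydroxy-6-methyl-4-(triisopropylsilyloxy)benzoyl]oxy}-6-methylbenzoate | Cc1cc(O[Si](C(C)C)(C(C)C)C(C)C)cc(O)c1C(=O)Oc1cc(C)c(C(=O)OCc2ccccc2)c(OCc2ccccc2)c1 | intermediate
22 | benzyl 2-(benzyloxy)-4-{[2-methoxy-6-methyl-4-(triisopropylsilyloxy)benzoyl]oxy}-6-methylbenzoate | COc1cc(O[Si](C(C)C)(C(C)C)C(C)C)cc(C)c1C(=O)Oc1cc(C)c(C(=O)OCc2ccccc2)c(OCc2ccccc2)c1 | intermediate
23 | benzyl 2-(benzyloxy)-4-[(4-hydroxy-2-methoxy-6-methylbenzoyl)oxy]-6-methylbenzoate | COc1cc(O)cc(C)c1C(=O)Oc1cc(C)c(C(=O)OCc2ccccc2)c(OCc2ccccc2)c1 | intermediate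
24 | aryl sulfate: benzyl 2,4-dihydroxy-6-methyl-5-(sulfonatooxy)benzoate, potassium salt | Cc1c(OS(=O)(=O)[O-])c(O)cc(O)c1C(=O)OCc1ccccc1.[K+] | intermediate
25 | benzyl 2,4,5-trihydroxy-6-methylbenzoate | Cc1c(O)c(O)cc(O)c1C(=O)OCc1ccccc1 | intermediate
26 | benzyl 2,4,5-tris(benzyloxy)-6-methylbenzoate | Cc1c(OCc2ccccc2)c(OCc2ccccc2)cc(OCc2ccccc2)c1C(=O)OCc1ccccc1 | intermediate
27 | 2,4,5-tris(benzyloxy)-6-methylbenzoic acid | Cc1c(OCc2ccccc2)c(OCc2ccccc2)cc(OCc2ccccc2)c1C(=O)O | intermediate
28 | 2,4,5-tris(benzyloxy)-6-methylbenzoyl chloride | Cc1c(OCc2ccccc2)c(OCc2ccccc2)cc(OCc2ccccc2)c1C(Cl)=O | intermediate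
29 | benzyl 2-(benzyloxy)-4-[(2-methoxy-6-methyl-4-{[2,4,5-tris(benzyloxy)-6-methylbenzoyl]oxy}benzoyl)oxy]-6-methylbenzoate | COc1cc(OC(=O)c2c(OCc3ccccc3)cc(OCc3ccccc3)c(OCc3ccccc3)c2C)cc(C)c1C(=O)Oc1cc(C)c(C(=O)OCc2ccccc2)c(OCc2ccccc2)c1 | intermediate
30 | target | COc1cc(OC(=O)c2c(O)cc(O)c(O)c2C)cc(C)c1C(=O)Oc1cc(C)c(C(=O)O)c(O)c1 | target

**Step count and risks**

Total step count: 19.
Longest linear sequence: 10 steps (steps 1–4, 9, 12, 13, 14, 18, 19; the branch through steps 5–9 is equally long).

Step 12 (key step). What may go wrong: photoisomerisation of the E alkene, after which the Z vinylketene can close through the ester carbonyl oxygen to a 2-pyranone; capture of the ketene by the phenol that is being formed; photo-Fries cleavage of the aryl ester. Fallback: ring B is taken preformed from orsellinic acid and joined to ring C by classical depside esterification. It sets out from MOM ether 3 and phenol 5 and comes back to the route at phenol 23. The chelated 2-hydroxyl of 3 is methylated (MeI, K2CO3, DMF, 50 °C) to benzyl 2-methoxy-4-(methoxymethoxy)-6-methylbenzoate F1. Hydrogenolysis (H2, Pd/C, EtOAc) should give 2-methoxy-4-(methoxymethoxy)-6-methylbenzoic acid F2. DCC/DMAP esterification with 5 in toluene should give benzyl 2-(benzyloxy)-4-{[2-methoxy-4-(methoxymethoxy)-6-methylbenzoyl]oxy}-6-methylbenzoate F3. HCl in MeOH/THF then removes the MOM group to give 23.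

Step 11. What may go wrong: attack of the amide base at silicon or O-to-C silyl migration in the lithiated species, incomplete elimination from the E isomer, and loss of the volatile, moisture-sensitive ynol ether on isolation. Fallback: the O–Si bond is made last instead of first. It sets out from silyl triflate 14 and comes back at alkyne 16. Acetylene (commercial gas) in THF at −78 °C is converted with n-BuLi into lithium acetylide F4, which lithium tert-butyl peroxide (from t-BuOOH and LiN(SiMe3)2) should oxidise to lithium ethynolate F5. Compound 14 at −78 °C then silylates the ynolate on oxygen, the bulky silyl group disfavouring attack at carbon, to give 16.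

Step 15. What may go wrong: low conversion, usual for persulfate oxidations; over-oxidation of the hydroxyquinol to a quinone in the alkaline medium; partial loss of the benzyl ester during the hot acid hydrolysis of the sulfate. Fallback: the C5 oxygen is introduced through a halide. It sets out from 2 and comes back at 26. Compound 2 is dibenzylated (BnBr, K2CO3, DMF) to benzyl 2,4-bis(benzyloxy)-6-methylbenzoate F6. NBS in MeCN should brominate C5 (para to the 2-benzyloxy group, whereas C3 lies between two ethers) to benzyl 2,4-bis(benzyloxy)-5-bromo-6-methylbenzoate F7. Miyaura borylation (B2pin2, PdCl2(dppf), KOAc, dioxane, 90 °C) should give benzyl 2,4-bis(benzyloxy)-6-methyl-5-(4,4,5,5-tetramethyl-1,3,2-dioxaborolan-2-yl)benzoate F8. Oxidation (H2O2, aq NaOH, THF, 0 °C) gives benzyl 2,4-bis(benzyloxy)-5-hydroxy-6-methylbenzoate F9, and benzylation (BnBr, K2CO3, DMF) gives 26.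

**Further compounds**

F1 | step 12 | benzyl 2-methoxy-4-(methoxymethoxy)-6-methylbenzoate | COCOc1cc(C)c(C(=O)OCc2ccccc2)c(OC)c1
F2 | step 12 | 2-methoxy-4-(methoxymethoxy)-6-methylbenzoic acid | COCOc1cc(C)c(C(=O)O)c(OC)c1
F3 | step 12 | benzyl 2-(benzyloxy)-4-{[2-methoxy-4-(methoxymethoxy)-6-methylbenzoyl]oxy}-6-methylbenzoate | COCOc1cc(C)c(C(=O)Oc2cc(C)c(C(=O)OCc3ccccc3)c(OCc3ccccc3)c2)c(OC)c1
F4 | step 11 | lithium acetylide | [Li+].[C-]#C
F5 | step 11 | lithium ethynolate | [Li+].[O-]C#C
F6 | step 15 | benzyl 2,4-bis(benzyloxy)-6-methylbenzoate | Cc1cc(OCc2ccccc2)cc(OCc2ccccc2)c1C(=O)OCc1ccccc1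
F7 | step 15 | benzyl 2,4-bis(benzyloxy)-5-bromo-6-methylbenzoate | Cc1c(Br)c(OCc2ccccc2)cc(OCc2ccccc2)c1C(=O)OCc1ccccc1
F8 | step 15 | benzyl 2,4-bis(benzyloxy)-6-methyl-5-(4,4,5,5-tetramethyl-1,3,2-dioxaborolan-2-yl)benzoate | Cc1c(B2OC(C)(C)C(C)(C)O2)c(OCc2ccccc2)cc(OCc2ccccc2)c1C(=O)OCc1ccccc1
F9 | step 15 | benzyl 2,4-bis(benzyloxy)-5-hydroxy-6-methylbenzoate | Cc1c(O)c(OCc2ccccc2)cc(OCc2ccccc2)c1C(=O)OCc1ccccc1
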